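**Strategy.** The target is the all-(−)-epiafzelechin trimer with two 4β→8 interflavan bonds. Both C4–C8 bonds are cut first, so that one tri-O-benzyl monomer serves as all three units. Everything rests on how that monomer's ring C is made: a five-membered 3-methylene-2,3-dihydrobenzofuran ring (O1, C2, C3, C4a, C8a) is enlarged by an oxidative 1,2-shift of bond C3–C4a onto the exocyclic carbon, which becomes C4, giving the flavan-3-one in one operation. The step exploits the phloroglucinol ring A: C4a, ortho to the O1-bearing C8a and to C5–O and para to C7–O, is an exceptional migrating group. Dynamic kinetic resolution then sets C2 and C3.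

Key step: step 4

Assumption: the (R,R)-configured ruthenium catalyst of step 5 is taken to deliver the (2R,3R)-alcohol, by analogy with cis-selective reductions of 2-aryl cycloalkanones; if the sense proves opposite, the (S,S) catalyst is used instead.

Step 1
Reactants: 1 3,5-bis(benzyloxy)phenol
Product: 2 3,5-bis(benzyloxy)-2-iodophenol
Conditions: NIS (1.0 equiv), CH2Cl2, −40 to 0 °C, dark
Reagents that add atoms: N-iodosuccinimide, O=C1CCC(=O)N1I
Why: Electrophilic aromatic iodination should occur at C2, which is ortho to the free hydroxyl and less hindered than C4 between the two benzyloxy groups, and one equivalent at low temperature limits di-iodination.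

Step 2
Reactants: 3 1-(benzyloxy)-4-ethynylbenzene
Product: 5 1-(benzyloxy)-4-(propa-1,2-dien-1-yl)benzene, via propargylic amine 4 (not isolated)
Conditions: (CH2O)n, Cy2NH, CuI (0.5 equiv), 1,4-dioxane, reflux
Reagents that add atoms: paraformaldehyde (as formaldehyde), C=O
Why: Crabbé homologation, in which the copper-mediated Mannich reaction gives the propargylic amine and its 1,5-hydride shift with loss of imine should deliver the terminal allene.

Step 3
Reactants: 2 3,5-bis(benzyloxy)-2-iodophenol; 5 1-(benzyloxy)-4-(propa-1,2-dien-1-yl)benzene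
Product: 6 rac-4,6-bis(benzyloxy)-2-[4-(benzyloxy)phenyl]-3-methylidene-2,3-dihydro-1-benzofuran
Conditions: Pd(OAc)2 (5 mol %), PPh3 (10 mol %), K2CO3, n-Bu4NCl, DMF, 60 °C
Reagents that add atoms: none
Why: Larock heteroannulation of a 1,2-diene, in which the arylpalladium species from 2 adds to the central allene carbon and the phenoxide closes the five-membered ring at the aryl-substituted, more cation-stabilising terminus of the π-allyl complex, which should leave the exocyclic methylene and a racemic C2 centre.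

Step 4
Reactants: 6 rac-4,6-bis(benzyloxy)-2-[4-(benzyloxy)phenyl]-3-methylidene-2,3-dihydro-1-benzofuran
Product: 9 rac-5,7-bis(benzyloxy)-2-[4-(benzyloxy)phenyl]chroman-3-one, via methoxy iodonium adduct 7 (not isolated), via dimethyl ketal 8 (not isolated)
Conditions: PhI(OH)OTs (1.1 equiv), MeOH–H2O 95:5, 0 °C to rt; then 1 M HCl, THF, rt
Reagents that add atoms: water, O
Why: The electrophilic trivalent iodine reagent adds to the exocyclic CH2 of 6 and methanol captures the benzylic cation at C3 to give 7; the electron-rich ring A carbon (future C4a), antiperiplanar to the C–I bond, then migrates from C3 to the exocyclic carbon with loss of iodobenzene, and the methoxy-stabilised oxocarbenium ion at C3 is trapped as ketal 8 and hydrolysed to ketone 9. The closest known reaction type is the hypervalent-iodine-mediated oxidative ring expansion of 1-methylene benzocycloalkanes to β-benzocycloalkenones, a semipinacol-type 1,2-aryl shift. Ring C is not closed by a cyclisation but by ring enlargement: bond C3–C4a of the five-membered ring shifts to the exocyclic carbon, which becomes C4 of the six-membered ring. No stereocentre is created, since C3 becomes a carbonyl carbon and C2 is carried through as the racemate that step 5 resolves dynamically. The step needs the aryl shift to outrun migration of C2, loss of the C2 proton to the aromatic benzofuran and attack of the reagent on the arene; the two ortho oxygens and the para oxygen on the migrating carbon should make phenonium-type participation very fast, the leaving-group ability of iodobenzene makes the shift irreversible, and methanol as solvent should capture the C3 cation before elimination.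

Step 5
Reactants: 9 rac-5,7-bis(benzyloxy)-2-[4-(benzyloxy)phenyl]chroman-3-one
Product: 10 (2R,3R)-5,7-bis(benzyloxy)-2-[4-(benzyloxy)phenyl]chroman-3-ol (5,7,4′-tri-O-benzyl-(−)-epiafzelechin)
Conditions: RuCl(p-cymene)[(R,R)-TsDPEN] (1 mol %), HCO2H–Et3N (1:1), EtOAc, 40 °C, argon
Reagents that add atoms: none
Why: Noyori asymmetric transfer hydrogenation under dynamic kinetic resolution, in which C2 (benzylic, α to the ketone and to O1) epimerises by enolisation in the amine buffer while the chiral ruthenium hydride reduces one enantiomer faster and delivers hydride to C3 anti to the 2-aryl group, so that C2 (R) and C3 (R, 2,3-cis) should both be set by the catalyst.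

Step 6
Reactants: 10 (2R,3R)-5,7-bis(benzyloxy)-2-[4-(benzyloxy)phenyl]chroman-3-ol
Product: 11 (2R,3R,4S)-5,7-bis(benzyloxy)-2-[4-(benzyloxy)phenyl]-4-(2-ethoxyethoxy)chroman-3-ol
Conditions: DDQ (2 equiv), 2-ethoxyethanol, CH2Cl2, rt
Reagents that add atoms: 2-ethoxyethanol, CCOCCO
Why: Benzylic oxidation by DDQ (hydride abstraction at C4, assisted by the ring A oxygens) should give a quinone-methide-type cation that the alcohol captures on the β face, anti to the 2-aryl and 3-hydroxyl groups (4β, 4S), a centre that is ionised again in the coupling steps.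

Step 7
Reactants: 11 (2R,3R,4S)-5,7-bis(benzyloxy)-2-[4-(benzyloxy)phenyl]-4-(2-ethoxyethoxy)chroman-3-ol; 10 (2R,3R)-5,7-bis(benzyloxy)-2-[4-(benzyloxy)phenyl]chroman-3-ol
Product: 12 hexa-O-benzyl epiafzelechin-(4β→8)-epiafzelechin
Conditions: Yb(OTf)3 (cat.), CH2Cl2, 0 °C to rt, 10 in four-fold excess (excess recovered)
Reagents that add atoms: none
Why: Lewis-acid-catalysed Friedel–Crafts interflavan coupling, in which ionisation of the C4 ether gives the ring-A-stabilised benzylic cation and C8 of the excess nucleophile should attack it anti to the 3-hydroxyl and 2-aryl groups, setting C4 of the upper unit as 4β (R) with 4→8 regiochemistry.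

Step 8
Reactants: 11 (2R,3R,4S)-5,7-bis(benzyloxy)-2-[4-(benzyloxy)phenyl]-4-(2-ethoxyethoxy)chroman-3-ol; 12 hexa-O-benzyl epiafzelechin-(4β→8)-epiafzelechin
Product: 13 nona-O-benzyl epiafzelechin-(4β→8)-epiafzelechin-(4β→8)-epiafzelechin
Conditions: Yb(OTf)3 (cat.), CH2Cl2, 0 °C to rt, 12 in three-fold excess (excess recovered)
Reagents that add atoms: none
Why: The same Friedel–Crafts coupling, in which the free C8 of the upper unit of 12 is the most accessible nucleophilic position and attack on the β face of the cation from 11 should set the new C4 centre as 4β (R), while the C4 descriptor of the former upper unit changes from R to S by priority only.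

Step 9
Reactants: 13 nona-O-benzyl epiafzelechin-(4β→8)-epiafzelechin-(4β→8)-epiafzelechin
Product: 14 (−)-epiafzelechin-(4β→8)-(−)-epiafzelechin-(4β→8)-(−)-epiafzelechin (CNP0191553.1)
Conditions: H2 (1 atm), Pd(OH)2/C, THF–MeOH–H2O, rt
Reagents that add atoms: none
Why: Hydrogenolysis of the nine benzyl ethers under neutral conditions should leave the acid-sensitive interflavan bonds and all eight stereocentres untouched.

**Compound list**

1 | 3,5-bis(benzyloxy)phenol | Oc1cc(OCc2ccccc2)cc(OCc2ccccc2)c1 | starting material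
2 | 3,5-bis(benzyloxy)-2-iodophenol | Oc1cc(OCc2ccccc2)cc(OCc2ccccc2)c1I | intermediate
3 | 1-(benzyloxy)-4-ethynylbenzene | C#Cc1ccc(OCc2ccccc2)cc1 | starting material
4 | N,N-dicyclohexyl-3-[4-(benzyloxy)phenyl]prop-2-yn-1-amine (not isolated) | C1CCCCC1N(CC#Cc1ccc(OCc2ccccc2)cc1)C1CCCCC1 | intermediate
5 | 1-(benzyloxy)-4-(propa-1,2-dien-1-yl)benzene | C=C=Cc1ccc(OCc2ccccc2)cc1 | intermediate
6 | rac-4,6-bis(benzyloxy)-2-[4-(benzyloxy)phenyl]-3-methylidene-2,3-dihydro-1-benzofuran | C=C1C(c2ccc(OCc3ccccc3)cc2)Oc2cc(OCc3ccccc3)cc(OCc3ccccc3)c21 | intermediate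
7 | rac-{[4,6-bis(benzyloxy)-2-[4-(benzyloxy)phenyl]-3-methoxy-2,3-dihydro-1-benzofuran-3-yl]methyl}(phenyl)iodonium tosylate (not isolated) | COC1(C[I+]c2ccccc2)C(c2ccc(OCc3ccccc3)cc2)Oc2cc(OCc3ccccc3)cc(OCc3ccccc3)c21.Cc1ccc(S(=O)(=O)[O-])cc1 | intermediate
8 | rac-5,7-bis(benzyloxy)-2-[4-(benzyloxy)phenyl]-3,3-dimethoxychroman (not isolated) | COC1(OC)Cc2c(OCc3ccccc3)cc(OCc3ccccc3)cc2OC1c1ccc(OCc2ccccc2)cc1 | intermediate
9 | rac-5,7-bis(benzyloxy)-2-[4-(benzyloxy)phenyl]chroman-3-one | O=C1Cc2c(OCc3ccccc3)cc(OCc3ccccc3)cc2OC1c1ccc(OCc2ccccc2)cc1 | intermediate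
10 | (2R,3R)-5,7-bis(benzyloxy)-2-[4-(benzyloxy)phenyl]chroman-3-ol | c1c(OCc3ccccc3)cc(OCc3ccccc3)c2c1O[C@H](c1ccc(OCc3ccccc3)cc1)[C@H](O)C2 | intermediate
11 | (2R,3R,4S)-5,7-bis(benzyloxy)-2-[4-(benzyloxy)phenyl]-4-(2-ethoxyethoxy)chroman-3-ol | c1c(OCc3ccccc3)cc(OCc3ccccc3)c2c1O[C@H](c1ccc(OCc3ccccc3)cc1)[C@H](O)[C@H]2OCCOCC | intermediate
12 | (2R,3R,4R)-5,7-bis(benzyloxy)-2-[4-(benzyloxy)phenyl]-4-{(2R,3R)-5,7-bis(benzyloxy)-2-[4-(benzyloxy)phenyl]-3-hydroxychroman-8-yl}chroman-3-ol (hexa-O-benzyl dimer) | O(Cc1ccccc1)c1ccc([C@H]2Oc3c(c(OCc4ccccc4)cc(OCc4ccccc4)c3)[C@H](c3c(OCc4ccccc4)cc(OCc4ccccc4)c4c3O[C@H](c3ccc(OCc5ccccc5)cc3)[C@H](O)C4)[C@H]2O)cc1 | intermediate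
13 | nona-O-benzyl epiafzelechin-(4β→8)-epiafzelechin-(4β→8)-epiafzelechin (upper unit 2R,3R,4R; middle unit 2R,3R,4S; lower unit 2R,3R; benzyl ethers on O5, O7 and O4′ of each unit) | O(Cc1ccccc1)c1ccc([C@H]2Oc3c(c(OCc4ccccc4)cc(OCc4ccccc4)c3[C@H]3c4c(OCc5ccccc5)cc(OCc5ccccc5)cc4O[C@H](c4ccc(OCc5ccccc5)cc4)[C@@H]3O)[C@H](c3c(OCc4ccccc4)cc(OCc4ccccc4)c4c3O[C@H](c3ccc(OCc5ccccc5)cc3)[C@H](O)C4)[C@H]2O)cc1 | intermediate
14 | (−)-epiafzelechin-(4β→8)-(−)-epiafzelechin-(4β→8)-(−)-epiafzelechin, CNP0191553.1 (upper unit 2R,3R,4R; middle unit 2R,3R,4S; lower unit 2R,3R) | Oc1ccc([C@H]2Oc3c(c(O)cc(O)c3[C@H]3c4c(O)cc(O)cc4O[C@H](c4ccc(O)cc4)[C@@H]3O)[C@H](c3c(O)cc(O)c4c3O[C@H](c3ccc(O)cc3)[C@H](O)C4)[C@H]2O)cc1 | target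

**Step count.** Total: 9 steps. Longest linear sequence: 8 steps (steps 1, 3, 4, 5, 6, 7, 8, 9); step 2 is a one-step branch.

**Steps most likely to fail, with fallbacks**

Step 4. The C3 cation may lose the C2 proton and aromatise to the benzofuran, or the iodine reagent may attack the very electron-rich arene, before the aryl shift takes place. The fallback sets out from 6. Dihydroxylation (OsO4 cat., NMO, acetone–H2O) should give rac-4,6-bis(benzyloxy)-2-[4-(benzyloxy)phenyl]-3-(hydroxymethyl)-2,3-dihydro-1-benzofuran-3-ol F1. Selective sulfonylation of the primary hydroxyl (TsCl, pyridine, 0 °C) should give its mono-tosylate F2. Treatment with AlEt3 in CH2Cl2 at −78 °C then triggers the organoaluminium-promoted pinacol-type rearrangement, the same ring A carbon shifting onto the primary carbon with loss of tosylate, and the route is rejoined at ketone 9.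

Step 3. The phenoxide may close at the unsubstituted terminus of the π-allyl complex, or zerovalent palladium may re-ionise the allylic aryl ether so that the product drifts to the conjugated 3-benzylidene isomer or to the aromatic benzofuran. The fallback sets out from 2. Mitsunobu etherification (PPh3, DIAD, THF) with 1-[4-(benzyloxy)phenyl]prop-2-yn-1-ol F3, itself made from 4-(benzyloxy)benzaldehyde and ethynylmagnesium bromide, should give 1,5-bis(benzyloxy)-3-{1-[4-(benzyloxy)phenyl]prop-2-yn-1-yloxy}-2-iodobenzene F4. A 5-exo-dig aryl radical cyclisation (n-Bu3SnH, AIBN, toluene, 80 °C) then forms the exocyclic alkene without any π-allyl intermediate and comes back to the route at 6.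

Step 5. Epimerisation at C2 may be too slow relative to reduction, or the catalyst may discriminate the two faces poorly, so that the alcohol is formed in low enantiomeric purity. The fallback sets out from 9. Reduction with LiBH(s-Bu)3 (THF, −78 °C), hydride arriving anti to the 2-aryl group, should give racemic cis-5,7-bis(benzyloxy)-2-[4-(benzyloxy)phenyl]chroman-3-ol F5. Esterification with (S)-2-methoxy-2-phenylacetic acid (DCC, DMAP, CH2Cl2) gives two diastereomeric esters, the (2R,3R)-configured ester F6 and the (2S,3S)-configured ester F7, which are separated by chromatography. Saponification of F6 (LiOH, THF–H2O) comes back to the route at 10.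

Further compounds
F1 | step 4 | rac-4,6-bis(benzyloxy)-2-[4-(benzyloxy)phenyl]-3-(hydroxymethyl)-2,3-dihydro-1-benzofuran-3-ol | OCC1(O)C(c2ccc(OCc3ccccc3)cc2)Oc2cc(OCc3ccccc3)cc(OCc3ccccc3)c21
F2 | step 4 | rac-{4,6-bis(benzyloxy)-2-[4-(benzyloxy)phenyl]-3-hydroxy-2,3-dihydro-1-benzofuran-3-yl}methyl 4-methylbenzenesulfonate | Cc1ccc(S(=O)(=O)OCC2(O)C(c3ccc(OCc4ccccc4)cc3)Oc3cc(OCc4ccccc4)cc(OCc4ccccc4)c32)cc1
F3 | step 3 | rac-1-[4-(benzyloxy)phenyl]prop-2-yn-1-ol | C#CC(O)c1ccc(OCc2ccccc2)cc1
F4 | step 3 | rac-1,5-bis(benzyloxy)-3-{1-[4-(benzyloxy)phenyl]prop-2-yn-1-yloxy}-2-iodobenzene | C#CC(Oc1cc(OCc2ccccc2)cc(OCc2ccccc2)c1I)c1ccc(OCc2ccccc2)cc1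
F5 | step 5 | rac-(2R,3R)-5,7-bis(benzyloxy)-2-[4-(benzyloxy)phenyl]chroman-3-ol (racemic cis alcohol, one enantiomer drawn) | c1c(OCc3ccccc3)cc(OCc3ccccc3)c2c1O[C@H](c1ccc(OCc3ccccc3)cc1)[C@H](O)C2
F6 | step 5 | (2R,3R)-5,7-bis(benzyloxy)-2-[4-(benzyloxy)phenyl]chroman-3-yl (S)-2-methoxy-2-phenylacetate | c1c(OCc3ccccc3)cc(OCc3ccccc3)c2c1O[C@H](c1ccc(OCc3ccccc3)cc1)[C@H](OC(=O)[C@@H](OC)c1ccccc1)C2
F7 | step 5 | (2S,3S)-5,7-bis(benzyloxy)-2-[4-(benzyloxy)phenyl]chroman-3-yl (S)-2-methoxy-2-phenylacetate | c1c(OCc3ccccc3)cc(OCc3ccccc3)c2c1O[C@@H](c1ccc(OCc3ccccc3)cc1)[C@@H](OC(=O)[C@@H](OC)c1ccccc1)C2
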